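Assumption: both chiral starting materials are used as the commercial (R) enantiomers; atom labels follow halimane numbering (C1–C10 decalin, C11–C15 side chain, C16 = 13‑Me, C17 = 8‑Me, C18 = ester carbon on C4, C19 = 4‑Me, C20 = 9‑Me; α = face of H5).

**Retrosynthetic overview**
1. Oxirane: (13S,14S)-epoxy alcohol ⇐ (13S,14R)-13,14,15-triol by primary tosylate, terminal epoxide and Payne rearrangement (inversion at C14); formed last.
2. Ring A (C2–C3 and C4–C5 bonds, C4 and C5 stereocentres) ⇐ intramolecular Diels–Alder of a ring B 1‑vinylcyclohexene with a methacrylate tethered as the ester of the C13 tertiary alcohol; the bridging lactone is then opened to the C18 methyl ester.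
3. C13 ⇐ chelation-controlled MeMgBr addition next to C14, which comes from (R)-glycerate acetonide; C9 ⇐ Mukaiyama–Michael addition of a ring B enol ether to the glycerate-derived vinyl ketone.
4. Ring B with C8 ⇐ (R)-pulegone (α'-methylation, retro-aldol); ring B is bought, ring A is made by the cycloaddition, the oxirane closes at the end.

**Route**

Step 1
Reactants: 1 (R)-(+)-pulegone
Product: 2 (2S,3R)-2,3-dimethyl-6-(propan-2-ylidene)cyclohexan-1-one
Conditions: LiN(iPr)2, THF, −78 °C; MeI, −78 → 0 °C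
Reagents that add atoms: iodomethane, CI
Why: Kinetic α'-deprotonation gives the cross-conjugated enolate, which is methylated (enolate alkylation) mainly trans to the ring methyl; the new C2 centre is erased in step 3 and the bought centre (future C8) is untouched.

Step 2
Reactants: 2 (2S,3R)-2,3-dimethyl-6-(propan-2-ylidene)cyclohexan-1-one
Product: 3 (2S,3R)-2,3-dimethylcyclohexan-1-one
Conditions: 3 M aq. HCl, reflux, acetone distilled off
Reagents that add atoms: none
Why: Acid-catalysed retro-aldol (conjugate hydration, loss of acetone) removes the isopropylidene blocking group; the β-methyl centre cannot epimerize and C2 equilibrates to mainly trans.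

Step 3
Reactants: 3 (2S,3R)-2,3-dimethylcyclohexan-1-one
Product: 4 (R)-[(2,3-dimethylcyclohex-1-en-1-yl)oxy]trimethylsilane
Conditions: Me3SiCl, NaI, Et3N, MeCN, 23 °C
Reagents that add atoms: chlorotrimethylsilane, C[Si](C)(C)Cl
Why: Thermodynamic silyl enol ether formation (Me3SiI made in the flask) favours the tetrasubstituted enol ether (about 9:1; the minor regioisomer is removed here or after step 6), fixing the site for quaternization at C9.

Step 4
Reactants: 5 methyl (R)-2,2-dimethyl-1,3-dioxolane-4-carboxylate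
Product: 6 (R)-N-methoxy-N,2,2-trimethyl-1,3-dioxolane-4-carboxamide
Conditions: MeNH(OMe)·HCl, i-PrMgCl, THF, −20 °C
Reagents that add atoms: N,O-dimethylhydroxylamine hydrochloride, CNOC.Cl
Why: Weinreb amidation through the magnesium amide; the low temperature and fast acyl substitution leave the α-alkoxy stereocentre (future C14) intact.

Step 5
Reactants: 6 (R)-N-methoxy-N,2,2-trimethyl-1,3-dioxolane-4-carboxamide
Product: 7 1-[(4R)-2,2-dimethyl-1,3-dioxolan-4-yl]prop-2-en-1-one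
Conditions: CH2=CHMgBr, THF, −78 → 0 °C; inverse quench into cold 1 M HCl
Reagents that add atoms: vinylmagnesium bromide, C=C[Mg]Br
Why: Weinreb ketone synthesis stops at the chelated tetrahedral intermediate; the inverse acidic quench prevents aza-Michael addition of the released amine to the enone.

Step 6
Reactants: 4 (R)-[(2,3-dimethylcyclohex-1-en-1-yl)oxy]trimethylsilane; 7 1-[(4R)-2,2-dimethyl-1,3-dioxolan-4-yl]prop-2-en-1-one
Product: 8 (2S,3R)-2-{3-[(4R)-2,2-dimethyl-1,3-dioxolan-4-yl]-3-oxopropyl}-2,3-dimethylcyclohexan-1-one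
Conditions: BF3·OEt2, i-PrOH, CH2Cl2, −78 °C
Reagents that add atoms: none
Why: Mukaiyama–Michael addition: the enone attacks the tetrasubstituted enol ether carbon anti to the pseudoaxial neighbouring methyl, so the C9 chain ends trans to 8‑Me and the two methyls cis (9S); the alcohol additive traps silicon and suppresses enone oligomerization.

Step 7
Reactants: 8 (2S,3R)-2-{3-[(4R)-2,2-dimethyl-1,3-dioxolan-4-yl]-3-oxopropyl}-2,3-dimethylcyclohexan-1-one
Product: 10 (2S)-2-[(4R)-2,2-dimethyl-1,3-dioxolan-4-yl]-4-[(1S,2R)-1,2-dimethyl-6-oxocyclohexyl]butan-2-yl 2-methylprop-2-enoate, via bromomagnesium tertiary alkoxide 9 (not isolated)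
Conditions: MeMgBr, MgBr2·OEt2, CH2Cl2, −78 °C; then CH2=C(Me)COCl, DMAP (cat.), −78 → 23 °C
Reagents that add atoms: methylmagnesium bromide, C[Mg]Br; methacryloyl chloride, CC(=C)C(Cl)=O
Why: Cram-chelate Grignard addition: magnesium bridges the C13 carbonyl and the dioxolane O14 and methyl enters from the side of H14, giving 13S, while the α-quaternary ring ketone is spared; O-acylation of the alkoxide in the flask installs the tethered dienophile.

Step 8
Reactants: 10 (2S)-2-[(4R)-2,2-dimethyl-1,3-dioxolan-4-yl]-4-[(1S,2R)-1,2-dimethyl-6-oxocyclohexyl]butan-2-yl 2-methylprop-2-enoate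
Product: 11 (2S)-2-[(4R)-2,2-dimethyl-1,3-dioxolan-4-yl]-4-[(1S,6R)-1,6-dimethyl-2-{[(trifluoromethyl)sulfonyl]oxy}cyclohex-2-en-1-yl]butan-2-yl 2-methylprop-2-enoate
Conditions: KN(SiMe3)2, THF, −78 °C, 10 min; then PhNTf2, −78 → −40 °C
Reagents that add atoms: N-phenylbis(trifluoromethanesulfonimide), O=S(=O)(N(c1ccccc1)S(=O)(=O)C(F)(F)F)C(F)(F)F
Why: Enol triflate formation: the ketone can enolize only toward C5 (C9 is quaternary), and the hindered base at −78 °C removes the ketone α-proton faster than it touches the α-substituted tertiary acrylate.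

Step 9
Reactants: 11 (2S)-2-[(4R)-2,2-dimethyl-1,3-dioxolan-4-yl]-4-[(1S,6R)-1,6-dimethyl-2-{[(trifluoromethyl)sulfonyl]oxy}cyclohex-2-en-1-yl]butan-2-yl 2-methylprop-2-enoate
Product: 12 (2S)-2-[(4R)-2,2-dimethyl-1,3-dioxolan-4-yl]-4-[(1S,6R)-2-ethenyl-1,6-dimethylcyclohex-2-en-1-yl]butan-2-yl 2-methylprop-2-enoate
Conditions: CH2=CHSnBu3, Pd(PPh3)4 (5 mol%), LiCl, THF, 65 °C
Reagents that add atoms: tributyl(vinyl)stannane, C=C[Sn](CCCC)(CCCC)CCCC
Why: Stille coupling of the hindered enol triflate gives the 1‑vinylcyclohexene diene (C2=C1–C10=C5), whose s-cis form is favoured by the adjacent quaternary C9; no stereocentre is touched.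

Step 10
Reactants: 12 (2S)-2-[(4R)-2,2-dimethyl-1,3-dioxolan-4-yl]-4-[(1S,6R)-2-ethenyl-1,6-dimethylcyclohex-2-en-1-yl]butan-2-yl 2-methylprop-2-enoate
Product: 13 bridged lactone (4S,5R,8R,9S,13S,14R)-14,15-(isopropylidenedioxy)halim-1(10)-en-18,13-olide
Conditions: PhMe (5 mM), BHT (cat.), 170 °C, sealed tube
Reagents that add atoms: none
Why: Intramolecular Diels–Alder with the tether on the internal diene carbon: the five-atom ester tether from the β-oriented C9 chain can reach only the β face of C5 and only with the carbonyl endo over C10, so C4–C5 forms syn to C11 (5R, H5 α) with C18 β and C19 α (4S), C3 bonds to C2, and the new alkene is C1=C10.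

Step 11
Reactants: 13 bridged lactone (4S,5R,8R,9S,13S,14R)-14,15-(isopropylidenedioxy)halim-1(10)-en-18,13-olide
Product: 16 methyl (1S,5S,6R,8aR)-1,5,6-trimethyl-5-[(3S,4R)-3,4,5-trihydroxy-3-methylpentyl]-1,2,3,5,6,7,8,8a-octahydronaphthalene-1-carboxylate, via diol lactone 14 (not isolated), via ring-expanded primary lactone 15 (not isolated)
Conditions: p-TsOH (cat.), MeOH, 23 °C; then NaOMe (excess), MeOH, 50 °C
Reagents that add atoms: methanol, CO
Why: Acid transketalization frees the 14,15-diol, whose alkoxide then takes the hindered acyl group from the tertiary O13 to the primary O15 (intramolecular acyl transfer), and the relaxed primary ester is transesterified by methoxide to the C18 methyl ester; no stereocentre is involved.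

Step 12
Reactants: 16 methyl (1S,5S,6R,8aR)-1,5,6-trimethyl-5-[(3S,4R)-3,4,5-trihydroxy-3-methylpentyl]-1,2,3,5,6,7,8,8a-octahydronaphthalene-1-carboxylate
Product: 19 methyl (1S,5S,6R,8aR)-5-{2-[(2S,3S)-3-(hydroxymethyl)-2-methyloxiran-2-yl]ethyl}-1,5,6-trimethyl-1,2,3,5,6,7,8,8a-octahydronaphthalene-1-carboxylate, via primary tosylate 17 (not isolated), via terminal epoxide 18 (not isolated)
Conditions: TsCl, Et3N, Bu2SnO (cat.), CH2Cl2, 0 °C; then K2CO3, MeOH, 0 → 23 °C
Reagents that add atoms: none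
Why: Stannylene-directed sulfonylation of the primary OH, 3-exo-tet closure to the (14R) terminal epoxide, then Payne rearrangement: O13 opens the epoxide at C14 with inversion to give the more substituted (13S,14S) epoxide and the primary alcohol, the favoured side of the equilibrium; C13 keeps its C–O bond and the hindered methyl ester is inert to methanolic carbonate.

**Compound list**
1 | (R)-(+)-pulegone | C[C@@H]1CCC(=C(C)C)C(=O)C1 | starting material
2 | (2S,3R)-2,3-dimethyl-6-(propan-2-ylidene)cyclohexan-1-one (trans isomer shown, minor 2R epimer carried) | O=C1C(=C(C)C)CC[C@@H](C)[C@@H]1C | intermediate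
3 | (2S,3R)-2,3-dimethylcyclohexan-1-one (with minor 2R epimer) | O=C1CCC[C@@H](C)[C@@H]1C | intermediate
4 | (R)-[(2,3-dimethylcyclohex-1-en-1-yl)oxy]trimethylsilane | C[Si](C)(C)OC1=C(C)[C@H](C)CCC1 | intermediate
5 | methyl (R)-2,2-dimethyl-1,3-dioxolane-4-carboxylate | COC(=O)[C@H]1COC(C)(C)O1 | starting material
6 | (R)-N-methoxy-N,2,2-trimethyl-1,3-dioxolane-4-carboxamide | CON(C)C(=O)[C@H]1COC(C)(C)O1 | intermediate
7 | 1-[(4R)-2,2-dimethyl-1,3-dioxolan-4-yl]prop-2-en-1-one | C=CC(=O)[C@H]1COC(C)(C)O1 | intermediate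
8 | (2S,3R)-2-{3-[(4R)-2,2-dimethyl-1,3-dioxolan-4-yl]-3-oxopropyl}-2,3-dimethylcyclohexan-1-one | O=C1CCC[C@@H](C)[C@]1(C)CCC(=O)[C@H]1COC(C)(C)O1 | intermediate
9 | bromomagnesium (2S)-2-[(4R)-2,2-dimethyl-1,3-dioxolan-4-yl]-4-[(1S,2R)-1,2-dimethyl-6-oxocyclohexyl]butan-2-olate | O=C1CCC[C@@H](C)[C@]1(C)CC[C@](C)(O[Mg]Br)[C@H]1COC(C)(C)O1 | intermediate
10 | (2S)-2-[(4R)-2,2-dimethyl-1,3-dioxolan-4-yl]-4-[(1S,2R)-1,2-dimethyl-6-oxocyclohexyl]butan-2-yl 2-methylprop-2-enoate | O=C1CCC[C@@H](C)[C@]1(C)CC[C@](C)(OC(=O)C(C)=C)[C@H]1COC(C)(C)O1 | intermediate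
11 | (2S)-2-[(4R)-2,2-dimethyl-1,3-dioxolan-4-yl]-4-[(1S,6R)-1,6-dimethyl-2-{[(trifluoromethyl)sulfonyl]oxy}cyclohex-2-en-1-yl]butan-2-yl 2-methylprop-2-enoate | O=S(=O)(OC1=CCC[C@@H](C)[C@]1(C)CC[C@](C)(OC(=O)C(C)=C)[C@H]1COC(C)(C)O1)C(F)(F)F | intermediate
12 | (2S)-2-[(4R)-2,2-dimethyl-1,3-dioxolan-4-yl]-4-[(1S,6R)-2-ethenyl-1,6-dimethylcyclohex-2-en-1-yl]butan-2-yl 2-methylprop-2-enoate | C=CC1=CCC[C@@H](C)[C@]1(C)CC[C@](C)(OC(=O)C(C)=C)[C@H]1COC(C)(C)O1 | intermediate
13 | bridged lactone (4S,5R,8R,9S,13S,14R)-14,15-(isopropylidenedioxy)halim-1(10)-en-18,13-olide (nine-membered lactone from C18 to O13 across the β face) | O=C3[C@@]1(C)CCC=C2[C@H]1CC[C@@H](C)[C@]2(C)CC[C@](C)(O3)[C@H]1COC(C)(C)O1 | intermediate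
14 | diol lactone (4S,5R,8R,9S,13S,14R)-14,15-dihydroxyhalim-1(10)-en-18,13-olide | O=C3[C@@]1(C)CCC=C2[C@H]1CC[C@@H](C)[C@]2(C)CC[C@](C)(O3)[C@H](O)CO | intermediate
15 | ring-expanded primary lactone (4S,5R,8R,9S,13S,14R)-13,14-dihydroxyhalim-1(10)-en-18,15-olide (eleven-membered) | O=C3[C@@]1(C)CCC=C2[C@H]1CC[C@@H](C)[C@]2(C)CC[C@](C)(O)[C@H](O)CO3 | intermediate
16 | methyl (1S,5S,6R,8aR)-1,5,6-trimethyl-5-[(3S,4R)-3,4,5-trihydroxy-3-methylpentyl]-1,2,3,5,6,7,8,8a-octahydronaphthalene-1-carboxylate | COC(=O)[C@@]1(C)CCC=C2[C@H]1CC[C@@H](C)[C@]2(C)CC[C@](C)(O)[C@H](O)CO | intermediate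
17 | methyl (1S,5S,6R,8aR)-5-[(3S,4R)-3,4-dihydroxy-3-methyl-5-(tosyloxy)pentyl]-1,5,6-trimethyl-1,2,3,5,6,7,8,8a-octahydronaphthalene-1-carboxylate | COC(=O)[C@@]1(C)CCC=C2[C@H]1CC[C@@H](C)[C@]2(C)CC[C@](C)(O)[C@H](O)COS(=O)(=O)c1ccc(C)cc1 | intermediate
18 | methyl (1S,5S,6R,8aR)-5-{(3S)-3-hydroxy-3-[(2R)-oxiran-2-yl]butyl}-1,5,6-trimethyl-1,2,3,5,6,7,8,8a-octahydronaphthalene-1-carboxylate | COC(=O)[C@@]1(C)CCC=C2[C@H]1CC[C@@H](C)[C@]2(C)CC[C@](C)(O)[C@H]1CO1 | intermediate
19 | methyl (1S,5S,6R,8aR)-5-{2-[(2S,3S)-3-(hydroxymethyl)-2-methyloxiran-2-yl]ethyl}-1,5,6-trimethyl-1,2,3,5,6,7,8,8a-octahydronaphthalene-1-carboxylate (CNP0324371.1) | COC(=O)[C@@]1(C)CCC=C2[C@H]1CC[C@@H](C)[C@]2(C)CC[C@]1(C)O[C@H]1CO | target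

**Totals**
Total step count: 12. Longest linear sequence: 10 (steps 1–3 and 6–12, from pulegone).

**Three steps most likely to fail, each with a fallback**

Step 10 (intramolecular Diels–Alder). The transition state contains a nine-membered lactone whose ester cannot be fully planar, and at 170 °C the tertiary ester may eliminate or the acrylate may oligomerize. The fallback sets out from 12 and comes back at 15. p-TsOH in MeOH removes the acetonide of 12 to give (3S,4R)-1-[(1S,6R)-2-ethenyl-1,6-dimethylcyclohex-2-en-1-yl]-4,5-dihydroxy-3-methylpentan-3-yl 2-methylprop-2-enoate F7. Catalytic DBU in THF then moves the methacryloyl group from the tertiary O13 to the primary oxygen, giving (2R,3S)-5-[(1S,6R)-2-ethenyl-1,6-dimethylcyclohex-2-en-1-yl]-2,3-dihydroxy-3-methylpentyl 2-methylprop-2-enoate F8. Heating F8 in dilute toluene closes ring A through an eleven-membered lactone that can hold a normal Z ester. The chain still cannot carry the dienophile around the vinyl group to the α face, but endo/exo control is looser than with the short tether. The product is 15, which is methanolysed as in the second half of step 11.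

Step 6 (Mukaiyama–Michael addition creating the quaternary C9 with an epimerizable, polymerizable vinyl ketone). The fallback sets out from 6 (with 4) and comes back at 8. Ethynylmagnesium bromide converts 6 into 1-[(4R)-2,2-dimethyl-1,3-dioxolan-4-yl]prop-2-yn-1-one F1, a more reactive and less hindered acceptor. The lithium enolate released from 4 with MeLi (THF, 0 °C) adds to F1 at −78 °C to give (2R,3R)-2-{(1E)-3-[(4R)-2,2-dimethyl-1,3-dioxolan-4-yl]-3-oxoprop-1-en-1-yl}-2,3-dimethylcyclohexan-1-one F2 (same spatial arrangement at the quaternary carbon as in 8; the descriptor changes only because the vinyl group outranks the ring carbon). H2 over Pd/C in EtOAc saturates the C11=C12 bond of either alkene isomer and returns 8.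

Step 8 (enolization with a strong base in the presence of the methacrylate; Michael addition or anionic oligomerization could compete). The fallback sets out from 8 and comes back at 12; it installs the dienophile only after the diene is made. The alkoxide 9 is trapped with Et3SiOTf instead of the acid chloride to give (2S,3R)-2-{(3S)-3-[(4R)-2,2-dimethyl-1,3-dioxolan-4-yl]-3-[(triethylsilyl)oxy]butyl}-2,3-dimethylcyclohexan-1-one F3. KN(SiMe3)2 and PhNTf2 then give (5R,6S)-6-{(3S)-3-[(4R)-2,2-dimethyl-1,3-dioxolan-4-yl]-3-[(triethylsilyl)oxy]butyl}-5,6-dimethylcyclohex-1-en-1-yl trifluoromethanesulfonate F4. Stille vinylation as in step 9 gives triethyl({(2S)-2-[(4R)-2,2-dimethyl-1,3-dioxolan-4-yl]-4-[(1S,6R)-2-ethenyl-1,6-dimethylcyclohex-2-en-1-yl]butan-2-yl}oxy)silane F5. Bu4NF in THF frees (2S)-2-[(4R)-2,2-dimethyl-1,3-dioxolan-4-yl]-4-[(1S,6R)-2-ethenyl-1,6-dimethylcyclohex-2-en-1-yl]butan-2-ol F6. Its lithium alkoxide (n-BuLi, THF, −78 °C) is acylated with methacryloyl chloride to give 12.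

**Further compounds**
F1 | step 6 | 1-[(4R)-2,2-dimethyl-1,3-dioxolan-4-yl]prop-2-yn-1-one | C#CC(=O)[C@H]1COC(C)(C)O1
F2 | step 6 | (2R,3R)-2-{(1E)-3-[(4R)-2,2-dimethyl-1,3-dioxolan-4-yl]-3-oxoprop-1-en-1-yl}-2,3-dimethylcyclohexan-1-one | O=C1CCC[C@@H](C)[C@]1(C)/C=C/C(=O)[C@H]1COC(C)(C)O1
F3 | step 8 | (2S,3R)-2-{(3S)-3-[(4R)-2,2-dimethyl-1,3-dioxolan-4-yl]-3-[(triethylsilyl)oxy]butyl}-2,3-dimethylcyclohexan-1-one | O=C1CCC[C@@H](C)[C@]1(C)CC[C@](C)(O[Si](CC)(CC)CC)[C@H]1COC(C)(C)O1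
F4 | step 8 | (5R,6S)-6-{(3S)-3-[(4R)-2,2-dimethyl-1,3-dioxolan-4-yl]-3-[(triethylsilyl)oxy]butyl}-5,6-dimethylcyclohex-1-en-1-yl trifluoromethanesulfonate | O=S(=O)(OC1=CCC[C@@H](C)[C@]1(C)CC[C@](C)(O[Si](CC)(CC)CC)[C@H]1COC(C)(C)O1)C(F)(F)F
F5 | step 8 | triethyl({(2S)-2-[(4R)-2,2-dimethyl-1,3-dioxolan-4-yl]-4-[(1S,6R)-2-ethenyl-1,6-dimethylcyclohex-2-en-1-yl]butan-2-yl}oxy)silane | C=CC1=CCC[C@@H](C)[C@]1(C)CC[C@](C)(O[Si](CC)(CC)CC)[C@H]1COC(C)(C)O1
F6 | step 8 | (2S)-2-[(4R)-2,2-dimethyl-1,3-dioxolan-4-yl]-4-[(1S,6R)-2-ethenyl-1,6-dimethylcyclohex-2-en-1-yl]butan-2-ol | C=CC1=CCC[C@@H](C)[C@]1(C)CC[C@](C)(O)[C@H]1COC(C)(C)O1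
F7 | step 10 | (3S,4R)-1-[(1S,6R)-2-ethenyl-1,6-dimethylcyclohex-2-en-1-yl]-4,5-dihydroxy-3-methylpentan-3-yl 2-methylprop-2-enoate | C=CC1=CCC[C@@H](C)[C@]1(C)CC[C@](C)(OC(=O)C(C)=C)[C@H](O)CO
F8 | step 10 | (2R,3S)-5-[(1S,6R)-2-ethenyl-1,6-dimethylcyclohex-2-en-1-yl]-2,3-dihydroxy-3-methylpentyl 2-methylprop-2-enoate | C=CC1=CCC[C@@H](C)[C@]1(C)CC[C@](C)(O)[C@H](O)COC(=O)C(C)=C
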